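**The task.** Start from the catalyst's balance, not from the substrate.

| flask | substrate | free catalyst | time | remark |
|---|---|---|---|---|
| east | 18 mM (fed, over 15.0 h) | 18 µM | 15 h | all but substrate at the start; substrate goes in evenly over 15.0 h, the run ends at 15 h |
| north-east | 18 mM | 18 µM |  | one stirred flow tank at steady state, fed with the mixture as stated, mean residence time 15 h |
| south-east | 18 mM | 18 µM |  | one stirred flow tank at steady state, fed with the mixture as stated, mean residence time 75.0 h |
| north | 18 mM | 18 µM | 15 h | everything together in a closed stirred flask, run for 15 h |

    substrate + free catalyst → catalyst intermediate (k1 = 1.2 M⁻¹ s⁻¹)
    free catalyst ⇌ dormant form (K2 = 1.4, k2 = 1.1 × 10⁻⁴ s⁻¹)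
    target ⇌ isomer of the product (K3 = 1.1, k3 = 2.0 × 10⁻⁵ s⁻¹)
    catalyst intermediate → free catalyst + target (k4 = 0.023 s⁻¹)

- the set-up with the highest amount of target at the outlet or at the end, in percent of the substrate put in ("none" if the first two lie within 2 percentage points) (east / north-east / south-east / north / none)
- amount of target at the outlet or at the end, in percent of the substrate put in, east
- amount of target at the outlet or at the end, in percent of the substrate put in, north-east
- amount of target at the outlet or at the end, in percent of the substrate put in, south-east
- amount of target at the outlet or at the end, in percent of the substrate put in, north

**Catalyst balance.** I took north, the closed flask. Catalyst intermediate decays with a half-life of 30.1 s, shorter than the 1.02 h in which free catalyst and dormant form relax. That relaxation is short against the run of 15 h, so I held both balances. The rate then became Vm[substrate]/(Kh + [substrate]), with ceiling Vm = 1.49 mM h⁻¹. Kh = 46.0 mM is my working half-level: the [substrate] at which the charged catalyst, dormant form counted, runs at half its ceiling. It is a half-saturation constant widened by dormant form. Integrated, the rate gave the time to reach any [substrate]: (Kh ln(charge/[substrate]) + charge − [substrate])/Vm.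

**The bracket.** I held the opening rate for the whole run and allowed no isomer. Target in north then came to 34.9 %, my upper bound. The rate falls no faster than [substrate], so conversion reached at least 29.5 %. The balance share of that gave my lower bound, 14.0 %. To tighten, I put that substrate drop back into the integrated law and got a conversion of 31.0 %. Target and isomer of the product relax, both ways together, at 0.137 h⁻¹, and an even supply over the run keeps 69.8 % of the product as target. I committed to 21.6 %.

**The forecast.** The forecast named south-east, saying “its long residence time gives about 69% conversion”, with east 12 %, north-east 19 %, south-east 36 % and north 22.5 %, the figure for north lying inside my bracket for north and higher than my own figure.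

**The result.** The simulation gave east 13.1 %, north-east 19.0 %, south-east 36.0 % and north 22.6 %, so south-east came out highest. North lay inside my bracket.

**What ran.** In north the step from substrate and free catalyst to catalyst intermediate did half of its turnover by 6.20 h, with 67 % of the substrate still unbound at 15 h. Half of the turnover from target to isomer of the product came later, by 9.00 h, and 10.8 % stood as isomer of the product at 15 h. Kh turned that substrate reading into a time of 16.6 h, against the 15 h north took, and for north left to 60.0 h, with 19 % substrate and 41.5 % target, it gave 61.9 h.

The constants used here are assumed; what happens was integrated by code.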